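You have a stirred vessel of constant volume into which starting material goes in equal portions, while the two nucleophiles stand ready in it.

    starting material → intermediate (k1 = 0.38 /s)
    first nucleophile + intermediate ⇌ target (K2 = 1000 /M, k2 = 170 /M/s)
    second nucleophile + intermediate → other capture product (k3 = 5.8 /M/s)
    second nucleophile ⇌ dormant form (K4 = 0.49, k4 = 0.070 /s)

common to all: first nucleophile 1.30 equiv; second nucleophile 1.50 equiv; time 10 s

| run | starting material | remark |
|---|---|---|
| beta | 1.2 mM (in portions, 3) | the portions of starting material follow each other after 0.80 s, the first at the start |
| epsilon | 2.5 mM (in portions, 3) | the portions of starting material follow each other after 0.80 s, the first at the start |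
| delta | 5.0 mM (in portions, 3) | the portions of starting material follow each other after 0.80 s, the first at the start |

- "hardly changes" means that all values lie within two and a half points (for a concentration: within two and a half percent of the largest)
- run time (beta): 10 s

- [intermediate] at the end for beta, epsilon, delta, in this order
- the course of these numbers from the first flask to the last (rises, then falls / hardly changes / falls all the way / rises all the way / falls, then rises)

Keep a ledger, by hand, of the limiting reagent, which is the starting material, with first nucleophile at 1.30 equiv and second nucleophile at 1.50 equiv. Take the beta flask at the end of the run.

The first entry is what has not reacted. The portions have aged differently, and on average 3.13% of the charge is still starting material, so 1.16 mM has passed on.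

The second entry is the split between intermediate and target. The equilibrium constant 1000 /M means that 1.00 mM of free first nucleophile holds the two equal. With first nucleophile at its charge, this exchange relaxes with a half-life of 1.59 s, which is shorter than the time since the last portion, so you may reckon from the end state. Each target formed costs one first nucleophile, and that gives a first level of intermediate of 0.586 mM.

The third entry is capture. Second nucleophile exchanges with its dormant form with a relaxation half-life of 3.26 s, shorter than the run, so I reckon with about 1.21 mM free. Holding that and the first level for the whole run gives 0.0411 mM of other capture product.

Take this from the pool and solve the split again. The result is the balance level, the c(intermediate) at which the pool left after capture stands at equilibrium with target: 0.561 mM. The books close with 0.558 mM of target.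

The same entries for epsilon pass 2.42 mM, with first level 0.891 mM, capture 0.130 mM and balance level 0.824 mM. For delta they pass 4.84 mM, with 1.24 mM, 0.363 mM and 1.09 mM. My row therefore rises from flask to flask.

The forecast, holding that “the intermediate and target are nearly at equilibrium”, gives 0.6 mM, 0.88 mM and 1.13 mM, which rises all the way. Its numbers stand above mine in each of the flasks.

The simulation gives 0.599 mM, 0.870 mM and 1.14 mM, which rises all the way.

In beta, intermediate has a half-life of 2.8 s at 2.62 s by the forward rate of its path to target alone, shorter than the run of 10 s, and at the end intermediate is being made at 0.683 of the rate at which it is used up, each step taken net. The beta flask ends 0.0380 mM above its balance level, and the delta flask holds 1.14 mM of intermediate against a balance level of 1.09 mM, a difference of 0.0500 mM.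

The constants used here are those of an exercise; the flask was simulated.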